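Both quinate units (ring A, the acyl donor; ring B, the acyl acceptor; both of the unnatural (+)-quinic acid series) have C1 as the sole fully substituted ring carbon, holding O1 and the carboxyl carbon C7 between the C2 and C6 methylenes. Cutting C1–C6 and C2–C3 reduces each ring to 1,3-butadiene plus a 2-acyloxyacrolein. One ammonium-salt-catalysed enantioselective Diels–Alder reaction of 2-(benzoyloxy)acrolein, made by retro-cycloaddition from a dioxanone enol benzoate, therefore builds the carbocycle, both bonds and the C1 stereocentre. The C7 carboxyl then transmits C1 to C5, C4 and C3 through a bridged lactone; the inter-ring ester is forged at the bridgehead O1 of the lactone acetonide and both caffeoyl groups are attached together.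

Key step: step 3

Remark: quinate numbering is used throughout (C1 quaternary, C7 carboxyl, O5 the ring oxygen cis to C7); "(+)-series" means the mirror image of natural (−)-quinic acid, which the target SMILES encodes in both rings.
Assumption: (R)-1,1'-binaphthyl-2,2'-diamine is written as the catalyst antipode that gives (R)-6; should the first run give (S)-6 (read from the sign of rotation of 11 against natural (−)-quinic acid), the (S)-diamine is used and nothing else changes.

Step 1
Reactants: 1 2,2-dimethyl-1,3-dioxan-5-one; 2 benzoyl chloride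
Product: 3 2,2-dimethyl-4H-1,3-dioxin-5-yl benzoate
Conditions: Et3N, DMAP (cat.), CH2Cl2, 0 °C to rt
Reagents that add atoms: none
Why: Acyl transfer to the enol form of the doubly alpha-oxygenated ketone under amine/DMAP catalysis gives the enol benzoate (enol ester formation), the usual entry to 5-acyloxy-4H-1,3-dioxins; no stereocentre is formed.

Step 2
Reactants: 3 2,2-dimethyl-4H-1,3-dioxin-5-yl benzoate
Product: 4 2-(benzoyloxy)acrolein
Conditions: toluene, 110 °C, acetone distilled off, BHT (trace); used at once
Reagents that add atoms: none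
Why: A thermal retro-hetero-Diels–Alder reaction of the 4H-1,3-dioxin expels volatile acetone irreversibly and leaves the 2-acyloxyacrolein, which is stabilised with a radical inhibitor and not stored because it polymerises.

Step 3
Reactants: 4 2-(benzoyloxy)acrolein; 5 1,3-butadiene
Product: 6 (R)-1-formylcyclohex-3-en-1-yl benzoate
Conditions: (R)-1,1'-binaphthyl-2,2'-diamine (10 mol%), HNTf2 (19 mol%), 5 (10 equiv, condensed in), EtCN, −20 to 0 °C, sealed vessel
Reagents that add atoms: none
Why: Reversible condensation of a primary amino group of the catalyst with the formyl group of 4 gives a protonated aldimine, a far more electron-poor dienophile than the aldehyde, which combines with s-cis butadiene in one concerted suprafacial [4+2] event before hydrolysis releases 6 and the catalyst. The closest known reaction type is the chiral primary ammonium salt-catalysed Diels–Alder reaction of 2-acyloxyacroleins with cyclic and 2-substituted acyclic dienes. The single ring is closed by intermolecular [4+2] cycloaddition, forming C1–C6 and C2–C3 (quinate numbering) and leaving the C4=C5 alkene. The new C1 stereocentre is set by the catalyst alone: the second ammonium group hydrogen-bonds to the benzoyloxy carbonyl and so fixes the geometry of the aldiminium ion, while the binaphthyl backbone covers one face of its C=C bond. The only selectivity required is between the two faces of the dienophile, because butadiene is symmetric and contributes no stereocentre, so neither regiochemistry nor endo/exo orientation matters. The benzoyloxy group of 4 secures this by serving as the hydrogen-bond anchor and by making the aldiminium ion reactive enough for the unactivated diene at a temperature where the uncatalysed reaction should be slow.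

Step 4
Reactants: 6 (R)-1-formylcyclohex-3-en-1-yl benzoate
Product: 7 (R)-1-(benzoyloxy)cyclohex-3-ene-1-carboxylic acid
Conditions: NaClO2, NaH2PO4, 2-methyl-2-butene, t-BuOH/H2O, 0 °C to rt
Reagents that add atoms: sodium chlorite, [Na+].[O-]Cl=O
Why: Pinnick oxidation converts the non-enolisable aldehyde to the acid while 2-methyl-2-butene scavenges hypochlorous acid, so the ring alkene and the C1 stereocentre are untouched.

Step 5
Reactants: 7 (R)-1-(benzoyloxy)cyclohex-3-ene-1-carboxylic acid
Product: 8 (1R,4S,5S)-4-iodo-7-oxo-6-oxabicyclo[3.2.1]octan-1-yl benzoate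
Conditions: I2, KI, NaHCO3, H2O/CH2Cl2, 0 °C to rt, dark
Reagents that add atoms: iodine, II
Why: Iodolactonisation: the carboxylate opens the iodonium ion of the C4=C5 alkene in the favoured gamma-lactone (bicyclo[3.2.1]) mode, so O5 is delivered on the face of C7 dictated by C1 and iodine arrives anti on C4.

Step 6
Reactants: 8 (1R,4S,5S)-4-iodo-7-oxo-6-oxabicyclo[3.2.1]octan-1-yl benzoate
Product: 9 (1R,5S)-7-oxo-6-oxabicyclo[3.2.1]oct-3-en-1-yl benzoate
Conditions: DBU, toluene, 80 °C
Reagents that add atoms: none
Why: E2 dehydroiodination through the axial C4–I bond and the anti-periplanar C3–H (the bridgehead C5–H cannot be used) gives the C3=C4 alkene without touching C1 or C5.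

Step 7
Reactants: 9 (1R,5S)-7-oxo-6-oxabicyclo[3.2.1]oct-3-en-1-yl benzoate
Product: 11 (+)-quinic acid, via 1-O-benzoyl-(+)-1,5-quinide 10 (not isolated)
Conditions: OsO4 (2 mol%), NMO, acetone/H2O, rt; then 2 M NaOH, rt; then HCl to pH 2
Reagents that add atoms: osmium tetroxide, O=[Os](=O)(=O)=O; N-methylmorpholine N-oxide, C[N+]1([O-])CCOCC1; water, O; sodium hydroxide, [Na+].[OH-]
Why: Catalytic OsO4 syn-dihydroxylation should occur on the alkene face anti to the lactone bridge, setting the C3 and C4 hydroxyls cis to O1 and trans to O5, and the following saponification of the benzoate and the strained lactone gives the free acid after extraction of benzoic acid and passage through an acidic ion-exchange resin.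

Step 8
Reactants: 11 (+)-quinic acid
Product: 12 3,4-O-isopropylidene-(+)-1,5-quinide
Conditions: 2,2-dimethoxypropane, TsOH·H2O (cat.), acetone, reflux
Reagents that add atoms: 2,2-dimethoxypropane, COC(C)(C)OC
Why: Acid-catalysed ketalisation of the cis-3,4-diol with concurrent lactonisation of C7 onto O5 under dehydrating conditions is the classic one-step conversion of quinic acid into its lactone acetonide, applied here to the enantiomer, and leaves the bridgehead C1 hydroxyl free.

Step 9
Reactants: 12 3,4-O-isopropylidene-(+)-1,5-quinide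
Product: 15 3,4-O-isopropylidene-1,5-bis-O-(triethylsilyl)-(+)-quinic acid, via lithium 3,4-O-isopropylidene-(+)-quinate 13 (not isolated), via tris(triethylsilyl) quinate 14 (not isolated)
Conditions: LiOH·H2O, THF/H2O, 0 °C to rt; evaporate, toluene azeotrope; TESOTf (3.5 equiv), 2,6-lutidine, CH2Cl2, 0 °C to rt; then H2O/THF, rt
Reagents that add atoms: lithium hydroxide, [Li+].[OH-]; triethylsilyl triflate, CC[Si](CC)(CC)OS(=O)(=O)C(F)(F)F
Why: Saponification of the strained lactone, exhaustive silylation of the C5 and C1 hydroxyls and of the carboxylate with the silyl triflate, and selective hydrolysis of the much more labile silyl ester on addition of water give the acid with both hydroxyls masked, and no stereocentre is affected.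

Step 10
Reactants: 15 3,4-O-isopropylidene-1,5-bis-O-(triethylsilyl)-(+)-quinic acid; 12 3,4-O-isopropylidene-(+)-1,5-quinide
Product: 17 ring A bis-silylated quinoyl ester at O1 of the ring B quinide acetonide, via bis-silylated quinoyl chloride 16 (not isolated)
Conditions: 1-chloro-N,N,2-trimethylprop-1-en-1-amine, CH2Cl2, 0 °C to rt; then 12, DMAP (1.5 equiv), Et3N, toluene, 60 °C
Reagents that add atoms: none
Why: Neutral acyl chloride formation followed by DMAP-mediated acyl transfer (nucleophilic catalysis) to the C1 hydroxyl of 12, which is a bridgehead alcohol tied back by the lactone and the position at which quinide acetonides are normally acylated, while 16 has no alpha-hydrogen and so offers no ketene or epimerisation path.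

Step 11
Reactants: 17 ring A bis-silylated quinoyl ester at O1 of the ring B quinide acetonide
Product: 18 allyl ester of 17 with the ring B lactone opened (ring B O5–H free)
Conditions: allyl alcohol/THF (1:1), NaH (0.2 equiv), 0 °C; AcOH quench
Reagents that add atoms: allyl alcohol, C=CCO
Why: Alkoxide-catalysed transesterification opens the strained, alpha-acyloxy-activated lactone of ring B in excess allyl alcohol, while the inter-ring ester, flanked by two quaternary carbons, should resist attack and cannot migrate to the trans-disposed O5.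

Step 12
Reactants: 18 allyl ester of 17 with the ring B lactone opened
Product: 19 triol (ring A O1–H and O5–H, ring B O5–H; both acetonides and allyl ester kept)
Conditions: HF·pyridine, pyridine, THF, 0 °C to rt
Reagents that add atoms: none
Why: Fluoride-mediated cleavage of the two triethylsilyl ethers of ring A under buffered, non-basic conditions leaves the ketals, the allyl ester and the inter-ring ester intact and avoids base-induced relactonisation.

Step 13
Reactants: 20 caffeic acid
Product: 21 (E)-3-(3,4-diacetoxyphenyl)acrylic acid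
Conditions: Ac2O, pyridine, rt; aqueous work-up
Reagents that add atoms: acetic anhydride, CC(=O)OC(C)=O
Why: Pyridine-mediated acetylation of both phenols (any mixed anhydride at the carboxyl is hydrolysed on aqueous work-up) gives the standard protected caffeoyl donor.

Step 14
Reactants: 19 triol; 21 (E)-3-(3,4-diacetoxyphenyl)acrylic acid (2.6 equiv)
Product: 23 allyl ester of the bis(5-O-diacetylcaffeoyl) bis-acetonide dimer, via 3,4-di-O-acetylcaffeoyl chloride 22 (not isolated)
Conditions: (COCl)2, DMF (cat.), CH2Cl2, rt, evaporate; then 19, pyridine, DMAP (cat.), CH2Cl2, 0 °C to rt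
Reagents that add atoms: none
Why: Chemoselective esterification of the two secondary C5 hydroxyls with the cinnamoyl chloride under pyridine/DMAP is the usual way to acylate O5 next to a 3,4-acetonide, and the hindered tertiary ring A C1 hydroxyl should remain free.

Step 15
Reactants: 23 allyl ester of the bis(5-O-diacetylcaffeoyl) bis-acetonide dimer
Product: 24 free ring B carboxylic acid of 23
Conditions: Pd(PPh3)4 (5 mol%), N-methylaniline, THF, rt
Reagents that add atoms: none
Why: Tsuji–Trost-type deallylation, in which zerovalent palladium ionises the allyl ester to a pi-allyl complex that the weakly nucleophilic aniline captures, a scavenger chosen because it does not aminolyse the aryl acetates.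

Step 16
Reactants: 24 free ring B carboxylic acid of 23
Product: 25 target CNP0107948.2
Conditions: 1 M HCl (aq)/THF (1:3), rt to 35 °C; reversed-phase chromatography
Reagents that add atoms: none
Why: Dilute aqueous acid hydrolyses the four aryl acetates and both cyclic ketals, the customary final unmasking for caffeoylquinic acids, under which the cinnamate esters and the hindered inter-ring ester should survive and no C5 lactone can form because O5 is acylated.

Compound list
1 | 2,2-dimethyl-1,3-dioxan-5-one | CC1(C)OCC(=O)CO1 | starting material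
2 | benzoyl chloride | O=C(Cl)c1ccccc1 | starting material
3 | 2,2-dimethyl-4H-1,3-dioxin-5-yl benzoate | CC1(C)OCC(OC(=O)c2ccccc2)=CO1 | intermediate
4 | 2-(benzoyloxy)acrolein (3-oxoprop-1-en-2-yl benzoate) | C=C(OC(=O)c1ccccc1)C=O | intermediate
5 | 1,3-butadiene | C=CC=C | starting material
6 | (R)-1-formylcyclohex-3-en-1-yl benzoate | O=C[C@]1(OC(=O)c2ccccc2)CC=CCC1 | intermediate
7 | (R)-1-(benzoyloxy)cyclohex-3-ene-1-carboxylic acid | OC(=O)[C@]1(OC(=O)c2ccccc2)CC=CCC1 | intermediate
8 | (1R,4S,5S)-4-iodo-7-oxo-6-oxabicyclo[3.2.1]octan-1-yl benzoate (lactone O on quinate C5, iodine on C4 anti to it) | O1[C@H]2C[C@@](OC(=O)c3ccccc3)(C1=O)CC[C@@H]2I | intermediate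
9 | (1R,5S)-7-oxo-6-oxabicyclo[3.2.1]oct-3-en-1-yl benzoate | O1[C@H]2C[C@@](OC(=O)c3ccccc3)(C1=O)CC=C2 | intermediate
10 | (1R,3S,4S,5S)-3,4-dihydroxy-7-oxo-6-oxabicyclo[3.2.1]octan-1-yl benzoate (1-O-benzoyl-(+)-1,5-quinide) | O1[C@H]2C[C@@](OC(=O)c3ccccc3)(C1=O)C[C@H](O)[C@@H]2O | intermediate
11 | (+)-quinic acid, (1R,3S,4R,5S)-1,3,4,5-tetrahydroxycyclohexane-1-carboxylic acid | O[C@H]1C[C@@](O)(C(=O)O)C[C@H](O)[C@@H]1O | intermediate
12 | 3,4-O-isopropylidene-(+)-1,5-quinide (lactone C7–O5, acetonide on O3/O4, free bridgehead C1–OH) | O1[C@H]2C[C@@](O)(C1=O)C[C@@H]3OC(C)(C)O[C@H]23 | intermediate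
13 | lithium 3,4-O-isopropylidene-(+)-quinate | O[C@H]1C[C@@](O)(C(=O)[O-])C[C@@H]2OC(C)(C)O[C@H]12.[Li+] | intermediate
14 | triethylsilyl 3,4-O-isopropylidene-1,5-bis-O-(triethylsilyl)-(+)-quinate | CC[Si](CC)(CC)O[C@H]1C[C@@](O[Si](CC)(CC)CC)(C(=O)O[Si](CC)(CC)CC)C[C@@H]2OC(C)(C)O[C@H]12 | intermediate
15 | 3,4-O-isopropylidene-1,5-bis-O-(triethylsilyl)-(+)-quinic acid | CC[Si](CC)(CC)O[C@H]1C[C@@](O[Si](CC)(CC)CC)(C(=O)O)C[C@@H]2OC(C)(C)O[C@H]12 | intermediate
16 | 3,4-O-isopropylidene-1,5-bis-O-(triethylsilyl)-(+)-quinoyl chloride | CC[Si](CC)(CC)O[C@H]1C[C@@](O[Si](CC)(CC)CC)(C(Cl)=O)C[C@@H]2OC(C)(C)O[C@H]12 | intermediate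
17 | 3,4-O-isopropylidene-1-O-[3,4-O-isopropylidene-1,5-bis-O-(triethylsilyl)-(+)-quinoyl]-(+)-1,5-quinide | CC[Si](CC)(CC)O[C@H]1C[C@@](O[Si](CC)(CC)CC)(C(=O)O[C@@]3(C4=O)C[C@H](O4)[C@H]5OC(C)(C)O[C@H]5C3)C[C@@H]2OC(C)(C)O[C@H]12 | intermediate
18 | allyl 3,4-O-isopropylidene-1-O-[3,4-O-isopropylidene-1,5-bis-O-(triethylsilyl)-(+)-quinoyl]-(+)-quinate | CC[Si](CC)(CC)O[C@H]1C[C@@](O[Si](CC)(CC)CC)(C(=O)O[C@@]3(C(=O)OCC=C)C[C@H](O)[C@H]5OC(C)(C)O[C@H]5C3)C[C@@H]2OC(C)(C)O[C@H]12 | intermediate
19 | allyl 3,4-O-isopropylidene-1-O-[3,4-O-isopropylidene-(+)-quinoyl]-(+)-quinate (triol) | O[C@H]1C[C@@](O)(C(=O)O[C@@]3(C(=O)OCC=C)C[C@H](O)[C@H]5OC(C)(C)O[C@H]5C3)C[C@@H]2OC(C)(C)O[C@H]12 | intermediate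
20 | caffeic acid | OC(=O)/C=C/c1ccc(O)c(O)c1 | starting material
21 | (E)-3-(3,4-diacetoxyphenyl)acrylic acid | CC(=O)Oc1ccc(/C=C/C(=O)O)cc1OC(C)=O | intermediate
22 | (E)-3-(3,4-diacetoxyphenyl)acryloyl chloride | CC(=O)Oc1ccc(/C=C/C(Cl)=O)cc1OC(C)=O | intermediate
23 | allyl 5-O-(3,4-di-O-acetyl-(E)-caffeoyl)-3,4-O-isopropylidene-1-O-[5-O-(3,4-di-O-acetyl-(E)-caffeoyl)-3,4-O-isopropylidene-(+)-quinoyl]-(+)-quinate | O=C(/C=C/c1ccc(OC(C)=O)c(OC(C)=O)c1)O[C@H]1C[C@@](O)(C(=O)O[C@@]3(C(=O)OCC=C)C[C@H](OC(=O)/C=C/c4ccc(OC(C)=O)c(OC(C)=O)c4)[C@H]5OC(C)(C)O[C@H]5C3)C[C@@H]2OC(C)(C)O[C@H]12 | intermediate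
24 | 5-O-(3,4-di-O-acetyl-(E)-caffeoyl)-3,4-O-isopropylidene-1-O-[5-O-(3,4-di-O-acetyl-(E)-caffeoyl)-3,4-O-isopropylidene-(+)-quinoyl]-(+)-quinic acid | O=C(/C=C/c1ccc(OC(C)=O)c(OC(C)=O)c1)O[C@H]1C[C@@](O)(C(=O)O[C@@]3(C(=O)O)C[C@H](OC(=O)/C=C/c4ccc(OC(C)=O)c(OC(C)=O)c4)[C@H]5OC(C)(C)O[C@H]5C3)C[C@@H]2OC(C)(C)O[C@H]12 | intermediate
25 | 5-O-(E)-caffeoyl-1-O-[5-O-(E)-caffeoyl-(+)-quinoyl]-(+)-quinic acid (CNP0107948.2) | O=C(/C=C/c1ccc(O)c(O)c1)O[C@H]1C[C@@](O)(C(=O)O[C@@]2(C(=O)O)C[C@H](OC(=O)/C=C/c3ccc(O)c(O)c3)[C@@H](O)[C@@H](O)C2)C[C@H](O)[C@@H]1O | target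

Total step count: 16. Longest linear sequence: 15 steps (steps 1–12 and 14–16; step 13 is a one-step branch from caffeic acid, and 12 is used twice in step 10).

Steps most likely to fail

1. Step 3. The unactivated, gaseous diene may add too slowly to the aldiminium ion, so that the temperature needed lets the uncatalysed pathway erode the facial discrimination while 4 polymerises. The fallback sets out from 4 and 5 and returns at 7. The cycloaddition is run thermally without a chiral catalyst (toluene, 80 °C, sealed vessel, BHT) and should give racemic 1-formylcyclohex-3-en-1-yl benzoate F1. Pinnick oxidation of F1 as in step 4 gives racemic 1-(benzoyloxy)cyclohex-3-ene-1-carboxylic acid F2. The acid F2 is resolved by fractional crystallisation of its salt 1-phenylethylammonium (R)-1-(benzoyloxy)cyclohex-3-ene-1-carboxylate F3; the enantiomer of the amine is chosen so that the diastereomeric salt of the (R)-acid is the less soluble one. Acidification of F3 with dilute HCl releases 7.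

2. Step 10. Acyl transfer between a quaternary acyl chloride carrying a bulky silyloxy group and a tertiary alcohol may be too slow, so that hydrolysis or desilylation of 16 wins. The fallback sets out from 11 and returns at 19; it uses a ketal-activated acyl donor that needs no silyl group on O1. Kinetic ketalisation of 11 with 2,2-dimethoxypropane and TsOH in acetone at rt, stopped before lactonisation takes over, gives 3,4-O-isopropylidene-(+)-quinic acid 1,7-acetonide F4, in which O1 and C7 are tied into a spiro 2,2-dimethyl-1,3-dioxolan-4-one and O5–H is free. TESCl and imidazole convert F4 into 3,4-O-isopropylidene-5-O-(triethylsilyl)-(+)-quinic acid 1,7-acetonide F5. Deprotonation of 12 with NaN(SiMe3)2 in THF at −78 °C gives the sodium 1-alkoxide of 3,4-O-isopropylidene-(+)-1,5-quinide F6, which opens the dioxolanone carbonyl of F5 with loss of acetone. A cold acetic acid quench then gives 3,4-O-isopropylidene-1-O-[3,4-O-isopropylidene-5-O-(triethylsilyl)-(+)-quinoyl]-(+)-1,5-quinide F7, which has a free ring A C1 hydroxyl and the ring B lactone intact. Allyl alcoholysis of F7 as in step 11 gives allyl 3,4-O-isopropylidene-1-O-[3,4-O-isopropylidene-5-O-(triethylsilyl)-(+)-quinoyl]-(+)-quinate F8, and treatment of F8 with HF·pyridine as in step 12 gives 19.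

3. Step 9. Silylation of the axial tertiary C1 hydroxyl in the opened carboxylate may be incomplete, or the material may relactonise during the one-pot sequence. The fallback sets out from 12 and returns at 15, using temporary carboxyl protection. Allyl alcoholysis of 12 (allyl alcohol, NaH cat., 0 °C) gives allyl 3,4-O-isopropylidene-(+)-quinate F9. TESOTf and 2,6-lutidine convert F9 into allyl 3,4-O-isopropylidene-1,5-bis-O-(triethylsilyl)-(+)-quinate F10. Pd(PPh3)4 and morpholine then remove the allyl group of F10 to give 15.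

Further compounds
F1 | step 3 | racemic 1-formylcyclohex-3-en-1-yl benzoate | O=CC1(OC(=O)c2ccccc2)CC=CCC1
F2 | step 3 | racemic 1-(benzoyloxy)cyclohex-3-ene-1-carboxylic acid | OC(=O)C1(OC(=O)c2ccccc2)CC=CCC1
F3 | step 3 | 1-phenylethylammonium (R)-1-(benzoyloxy)cyclohex-3-ene-1-carboxylate (one antipode of the amine, whose configuration the SMILES omits) | [O-]C(=O)[C@]1(OC(=O)c2ccccc2)CC=CCC1.CC([NH3+])c1ccccc1
F4 | step 10 | 3,4-O-isopropylidene-(+)-quinic acid 1,7-acetonide | O[C@H]1C[C@@](OC(C)(C)O3)(C3=O)C[C@@H]2OC(C)(C)O[C@H]12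
F5 | step 10 | 3,4-O-isopropylidene-5-O-(triethylsilyl)-(+)-quinic acid 1,7-acetonide | CC[Si](CC)(CC)O[C@H]1C[C@@](OC(C)(C)O3)(C3=O)C[C@@H]2OC(C)(C)O[C@H]12
F6 | step 10 | sodium 1-alkoxide of 3,4-O-isopropylidene-(+)-1,5-quinide | [Na+].[O-][C@@]1(C2=O)C[C@H](O2)[C@H]3OC(C)(C)O[C@H]3C1
F7 | step 10 | 3,4-O-isopropylidene-1-O-[3,4-O-isopropylidene-5-O-(triethylsilyl)-(+)-quinoyl]-(+)-1,5-quinide | CC[Si](CC)(CC)O[C@H]1C[C@@](O)(C(=O)O[C@@]3(C4=O)C[C@H](O4)[C@H]5OC(C)(C)O[C@H]5C3)C[C@@H]2OC(C)(C)O[C@H]12
F8 | step 10 | allyl 3,4-O-isopropylidene-1-O-[3,4-O-isopropylidene-5-O-(triethylsilyl)-(+)-quinoyl]-(+)-quinate | CC[Si](CC)(CC)O[C@H]1C[C@@](O)(C(=O)O[C@@]3(C(=O)OCC=C)C[C@H](O)[C@H]5OC(C)(C)O[C@H]5C3)C[C@@H]2OC(C)(C)O[C@H]12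
F9 | step 9 | allyl 3,4-O-isopropylidene-(+)-quinate | O[C@H]1C[C@@](O)(C(=O)OCC=C)C[C@@H]2OC(C)(C)O[C@H]12
F10 | step 9 | allyl 3,4-O-isopropylidene-1,5-bis-O-(triethylsilyl)-(+)-quinate | CC[Si](CC)(CC)O[C@H]1C[C@@](O[Si](CC)(CC)CC)(C(=O)OCC=C)C[C@@H]2OC(C)(C)O[C@H]12
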